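## Retrosynthetic overview
1. The target (labdane numbering: 5R,10R trans-decalin, 8(9)-ene, 13E-ene) comes from its O-methyl ether methyl ester. One thiolate step removes both methyl groups.
2. C14–C15 (vinyl–benzyl) and C13–CH3 are cut together. This gives a bicyclic terminal alkyne, AlMe3 and methyl 3-(bromomethyl)-4-methoxybenzoate. Syn-methylalumination followed by cross-coupling fixes 13E.
3. Both rings and both stereocentres are cut in one move, back to an acyclic E,E-trienyne. A chiral proton starts the cyclase-like cascade at the isopropylidene end. Ring A closes first (C4–C5), ring B second (C9–C10), and the C8 cation ends by loss of H-9.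
4. The terminal alkyne is both the stop signal of the cascade and the masked 13E-alkene. The trienyne comes from (E,E)-farnesyl bromide and the propyne dianion.

Assumption: the (S)-ligand is taken to give the 5R,10R series, because the (R)-ligand is the one that leads to the antipodal (5S,10S) ambroxide-type series; if 5 responds with the opposite sense, the (R)-ligand is used and nothing else changes.

## Route

Step 1
Reactants: 1 propyne; 2 (2E,6E)-farnesyl bromide
Product: 5 (5E,9E)-6,10,14-trimethylpentadeca-5,9,13-trien-1-yne, via 1,3-dilithiopropyne 3 (not isolated), via lithium acetylide 4 (not isolated)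
Conditions: 1 (1.5 equiv), n-BuLi (3.0 equiv), TMEDA, Et2O–hexane, −78 → 0 °C; then 2, −78 → 23 °C; H2O
Reagents that add atoms: none
Why: This is a propargylic C-alkylation of the propyne dianion, in which the sp3 carbanion end is far more nucleophilic than the acetylide end and displaces the primary allylic bromide by SN2, so both E-alkenes stay intact, protonation frees the terminal alkyne, and no stereocentre is formed.

Step 2
Reactants: 5 (5E,9E)-6,10,14-trimethylpentadeca-5,9,13-trien-1-yne
Product: 9 (4aR,8aR)-5-(but-3-yn-1-yl)-1,1,4a,6-tetramethyl-1,2,3,4,4a,7,8,8a-octahydronaphthalene, via bicyclic C8 carbocation 6 (not isolated), via exocyclic alkene isomer 7 (not isolated), via trisubstituted alkene isomer 8 (not isolated)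
Conditions: (S)-2-(2-fluorobenzyloxy)-2'-hydroxy-1,1'-binaphthyl (1.1 equiv, recovered), SnCl4 (1.0 equiv), toluene, −78 °C, 48 h; then CF3CO2H (0.3 equiv), −78 → −40 °C, 6 h; sat. aq NaHCO3
Reagents that add atoms: none
Why: Proposed new method: the naphthol proton, acidified by SnCl4 inside the chiral binaphthyl pocket, adds to one face of the terminal isopropylidene alkene (the least hindered of the three), and the E,E-triene folds chair–chair so that ring A (C4–C5) and then ring B (C9–C10) close by anti addition across each E-alkene, which fixes 10-CH3 anti to 5-H (trans-decalin) while the face of protonation fixes 5R,10R; the terminal alkyne cannot carry the cascade on because that would need a bent cyclohexenyl or a primary vinyl cation, so cation 6 can only lose a proton, and CF3CO2H·SnCl4 re-protonates the kinetic alkenes 7 and 8 back to 6 until the material rests in the hindered tetrasubstituted alkene 9, the thermodynamic sink; closest known reaction type: enantioselective proton-initiated polyene cyclisation with a chiral and then an achiral Lewis-acid-assisted Brønsted acid (known with aryl, hydroxyl and carboxyl terminators), joined to the known acid equilibration of labd-8(17)-enes and labd-7-enes to labd-8-enes.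

Step 3
Reactants: 9 (4aR,8aR)-5-(but-3-yn-1-yl)-1,1,4a,6-tetramethyl-1,2,3,4,4a,7,8,8a-octahydronaphthalene; 10 methyl 3-(bromomethyl)-4-methoxybenzoate
Product: 12 methyl 4-methoxy-3-[(2E)-3-methyl-5-[(4aR,8aR)-2,5,5,8a-tetramethyl-3,4,4a,5,6,7,8,8a-octahydronaphthalen-1-yl]pent-2-en-1-yl]benzoate, via alkenyldimethylalane 11 (not isolated)
Conditions: AlMe3 (2 equiv), Cp2ZrCl2 (20 mol%), ClCH2CH2Cl, 0 → 23 °C; evaporate, THF; 10 (1.0 equiv), Pd(PPh3)4 (5 mol%), 23 °C; 1 M HCl
Reagents that add atoms: trimethylaluminium, C[Al](C)C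
Why: Negishi zirconium-catalysed methylalumination adds CH3 and Al syn with Al on the terminal carbon, so alane 11 is E, and the alkenyl–benzyl cross-coupling on zerovalent palladium goes with retention and sets the 13E alkene, while the hindered ring alkene, both stereocentres and the benzoate ester (THF-complexed alane, 23 °C) are left alone.

Step 4
Reactants: 12 methyl 4-methoxy-3-[(2E)-3-methyl-5-[(4aR,8aR)-2,5,5,8a-tetramethyl-3,4,4a,5,6,7,8,8a-octahydronaphthalen-1-yl]pent-2-en-1-yl]benzoate
Product: 14 4-hydroxy-3-[(2E)-3-methyl-5-[(4aR,8aR)-2,5,5,8a-tetramethyl-3,4,4a,5,6,7,8,8a-octahydronaphthalen-1-yl]pent-2-en-1-yl]benzoic acid, via disodium salt 13 (not isolated)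
Conditions: NaSEt (6 equiv), DMF, 120 °C; then 1 M HCl, 0 °C
Reagents that add atoms: none
Why: This is a nucleophilic (SN2) demethylation in which the soft thiolate attacks both O–CH3 carbons (aryl methyl ether and ester alkyl–oxygen cleavage) under non-acidic conditions, so neither alkene is protonated, the phenol cannot close onto the 13-ene, and the stereocentres and alkene geometry are untouched.

## Compound list
1 | propyne | CC#C | starting material
2 | (2E,6E)-farnesyl bromide, (2E,6E)-1-bromo-3,7,11-trimethyldodeca-2,6,10-triene | CC(C)=CCC/C(C)=C/CC/C(C)=C/CBr | starting material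
3 | 1,3-dilithiopropyne | [Li]CC#C[Li] | intermediate
4 | lithium acetylide of 5 | CC(C)=CCC/C(C)=C/CC/C(C)=C/CCC#C[Li] | intermediate
5 | (5E,9E)-6,10,14-trimethylpentadeca-5,9,13-trien-1-yne | CC(C)=CCC/C(C)=C/CC/C(C)=C/CCC#C | intermediate
6 | bicyclic C8 tertiary carbocation (trans-decalin; 5-H and 9-H on one face, 10-CH3 on the other) | C[C+]1CC[C@@H]2C(C)(C)CCC[C@@]2(C)[C@@H]1CCC#C | intermediate
7 | (1R,4aR,8aR)-1-(but-3-yn-1-yl)-5,5,8a-trimethyl-2-methylidenedecahydronaphthalene (8(17)-ene) | C=C1CC[C@@H]2C(C)(C)CCC[C@@]2(C)[C@@H]1CCC#C | intermediate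
8 | (1R,4aR,8aR)-1-(but-3-yn-1-yl)-2,5,5,8a-tetramethyl-1,4,4a,5,6,7,8,8a-octahydronaphthalene (7-ene) | CC1=CC[C@@H]2C(C)(C)CCC[C@@]2(C)[C@@H]1CCC#C | intermediate
9 | (4aR,8aR)-5-(but-3-yn-1-yl)-1,1,4a,6-tetramethyl-1,2,3,4,4a,7,8,8a-octahydronaphthalene (8(9)-ene) | CC1=C(CCC#C)[C@]2(C)CCCC(C)(C)[C@H]2CC1 | intermediate
10 | methyl 3-(bromomethyl)-4-methoxybenzoate | COC(=O)c1ccc(OC)c(CBr)c1 | starting material
11 | dimethyl[(1E)-2-methyl-4-[(4aR,8aR)-2,5,5,8a-tetramethyl-3,4,4a,5,6,7,8,8a-octahydronaphthalen-1-yl]but-1-en-1-yl]alane | CC1=C(CC/C(C)=C/[Al](C)C)[C@]2(C)CCCC(C)(C)[C@H]2CC1 | intermediate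
12 | methyl 4-methoxy-3-[(2E)-3-methyl-5-[(4aR,8aR)-2,5,5,8a-tetramethyl-3,4,4a,5,6,7,8,8a-octahydronaphthalen-1-yl]pent-2-en-1-yl]benzoate | CC1=C(CC/C(C)=C/Cc2cc(C(=O)OC)ccc2OC)[C@]2(C)CCCC(C)(C)[C@H]2CC1 | intermediate
13 | disodium phenoxide carboxylate of 14 | CC1=C(CC/C(C)=C/Cc2cc(C(=O)[O-])ccc2[O-])[C@]2(C)CCCC(C)(C)[C@H]2CC1.[Na+].[Na+] | intermediate
14 | 4-hydroxy-3-[(2E)-3-methyl-5-[(4aR,8aR)-2,5,5,8a-tetramethyl-3,4,4a,5,6,7,8,8a-octahydronaphthalen-1-yl]pent-2-en-1-yl]benzoic acid | CC1=C(CC/C(C)=C/Cc2cc(C(=O)O)ccc2O)[C@]2(C)CCCC(C)(C)[C@H]2CC1 | target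

## Step count and risks
Total step count: 4. Longest linear sequence: 4 (2 → 5 → 9 → 12 → 14). The recoverable chiral ligand is made by one O-alkylation of (S)-BINOL with 2-fluorobenzyl bromide and is not counted.

**Step 2 (highest risk).** No internal nucleophile ends the cascade, so four things are open:
- the ee, expected at 85–90 % and checked on 9 by chiral GC, and raised if needed by crystallising 14;
- whether 7 and 8 drain fully into 9;
- chloride-assisted capture of 6 by the alkyne;
- 1,2-shifts starting from 6.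

The fallback sets out from 2 and comes back at 9. It ends the cascade with a carboxyl group and builds the alkyne afterwards. Dilithioacetate (AcOH, LiN(i-Pr)2 2 equiv, THF–DMPU) is alkylated with 2 to give (4E,8E)-farnesylacetic acid F1. The same chiral acid, followed by CF3CO2H·SnCl4, cyclises F1, and the oxygen captures C8 anti, so no alkene regiochemistry arises. The product is the crystalline δ-lactone ent-ambreinolide F2, which can be recrystallised to enantiopurity. i-Bu2AlH (CH2Cl2, −78 °C) then gives the lactol F3. Dimethyl (1-diazo-2-oxopropyl)phosphonate with K2CO3 in MeOH homologates the open aldehyde form of F3 to the 8-hydroxy alkyne F4. Finally p-TsOH in toluene at 80 °C dehydrates F4 under equilibrating conditions to 9.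

**Step 3.** Residual AlMe3 or alane 11 may attack the ester of 10, methyl may transfer instead of alkenyl, and 10 may homocouple.

The fallback sets out from 9 and 10 and comes back at 12. It reverses the polarity of the coupling. Alane 11, made from 9 as in step 3, is quenched with I2 (THF, −30 °C) to the isolable (E)-alkenyl iodide F5. Zn dust and LiCl (THF, 0 °C) turn 10 into the ester-tolerant benzylic zinc bromide F6. Pd(PPh3)4 (3 mol%, THF, 23 °C) joins F5 and F6 with retention to give 12.

**Step 4.** Ether cleavage may stall once the carboxylate has formed, and long heating may erode the skipped aryl–allyl alkene.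

The fallback sets out from 10 and comes back at 14. It moves the ether cleavage to a stage where no alkene is present. BBr3 (CH2Cl2, −78 → 0 °C) converts 10 into methyl 3-(bromomethyl)-4-hydroxybenzoate F7. t-BuMe2SiOTf with 2,6-lutidine (−78 °C) gives the silyl ether bromide F8. F8 is coupled with alane 11 as in step 3 to give the silyl ether methyl ester F9. LiOH (THF–MeOH–H2O, 40 °C) then removes the aryl silyl ether and the ester in one flask to give 14.

## Further compounds
F1 | step 2 | (4E,8E)-5,9,13-trimethyltetradeca-4,8,12-trienoic acid (farnesylacetic acid) | CC(C)=CCC/C(C)=C/CC/C(C)=C/CCC(=O)O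
F2 | step 2 | ent-ambreinolide, (5R,8S,9S,10R)-14,15,16-trinorlabdan-13,8-olide | C[C@@]12CCCC([C@H]1CC[C@]3([C@H]2CCC(=O)O3)C)(C)C
F3 | step 2 | lactol of F2 (anomer mixture at C13) | C[C@@]12CCCC([C@H]1CC[C@]3([C@H]2CCC(O)O3)C)(C)C
F4 | step 2 | (5R,8S,9S,10R)-15,16-dinorlabd-13-yn-8-ol | C[C@@]12CCCC([C@H]1CC[C@]([C@H]2CCC#C)(C)O)(C)C
F5 | step 3 | (4aR,8aR)-5-[(3E)-4-iodo-3-methylbut-3-en-1-yl]-1,1,4a,6-tetramethyl-1,2,3,4,4a,7,8,8a-octahydronaphthalene | CC1=C(CC/C(C)=C/I)[C@]2(C)CCCC(C)(C)[C@H]2CC1
F6 | step 3 | [2-methoxy-5-(methoxycarbonyl)benzyl]zinc bromide | COC(=O)c1ccc(OC)c(C[Zn]Br)c1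
F7 | step 4 | methyl 3-(bromomethyl)-4-hydroxybenzoate | COC(=O)c1ccc(O)c(CBr)c1
F8 | step 4 | methyl 3-(bromomethyl)-4-[(tert-butyldimethylsilyl)oxy]benzoate | COC(=O)c1ccc(O[Si](C)(C)C(C)(C)C)c(CBr)c1
F9 | step 4 | methyl 4-[(tert-butyldimethylsilyl)oxy]-3-[(2E)-3-methyl-5-[(4aR,8aR)-2,5,5,8a-tetramethyl-3,4,4a,5,6,7,8,8a-octahydronaphthalen-1-yl]pent-2-en-1-yl]benzoate | CC1=C(CC/C(C)=C/Cc2cc(C(=O)OC)ccc2O[Si](C)(C)C(C)(C)C)[C@]2(C)CCCC(C)(C)[C@H]2CC1
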